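**Plan**
- Cuts: first the C=C that joins C5' to the isopropenyl unit (aldehyde plus methallyl phosphonate). Next the two ring B bonds C2'-C3' and C5'-C6'. Last the C1 units around C1' and ring C itself.
- Enabling feature: in ring B only C2' and C6', the neighbours of C1', carry hydrogen, so C2'-C1'-C6' is a symmetric malonaldehyde standing on C3 of ring C. The remaining run C3'(O)-C4'(O)-C5'(C) is the C4-C3-C2(-C1) chain of a 4-alkoxyacetoacetate.
- Forward order: ring A is bought as phloroacetophenone and ring C closes in a Vilsmeier-Haack formylation. The 3-formyl carbon (future C1') is flanked with two C1 units by Wittig and orthoformate chemistry. Ring B closes last, in a [3+3] cyclocondensation with a 1,3-bis(silyloxy)diene.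
- Protecting groups: three benzyl ethers and a benzyl ester pass the Lewis acid step and fall together in one hydrogenolysis, before any diene, aldehyde or sulfur is present. Silyl ethers then cover thioester formation, Fukuyama reduction and olefination.
- Stereochemistry: there is no stereocentre. The single element, the E double bond of the dienyl chain, comes from the Horner-Wadsworth-Emmons step.

Key step: step 9

Assumption: enol ether, silyl enol ether and enolate geometries are drawn as one isomer for definiteness; they may be mixtures or fluxional, and all of them vanish when ring B becomes aromatic.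

Step 1
Reactants: 1 2,4,6-trihydroxyacetophenone; 2 benzyl bromide
Product: 3 1-[2,4-bis(benzyloxy)-6-hydroxyphenyl]ethan-1-one
Conditions: K2CO3 (2.2 equiv), 2 (2.1 equiv), DMF, 60 °C
Reagents that add atoms: none
Why: Williamson etherification; once the para and one ortho hydroxyl are alkylated, the last hydroxyl is locked in a hydrogen bond to the acetyl C=O and is too poor a nucleophile at this stoichiometry, which leaves exactly the phenol that becomes O1.

Step 2
Reactants: 3 1-[2,4-bis(benzyloxy)-6-hydroxyphenyl]ethan-1-one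
Product: 4 5,7-bis(benzyloxy)-4-oxo-4H-chromene-3-carbaldehyde
Conditions: POCl3, DMF, 0 → 50 °C; then ice-water
Reagents that add atoms: N,N-dimethylformamide CN(C)C=O; water O
Why: Vilsmeier-Haack synthesis of 3-formylchromones: the acetyl CH3 is formylated twice, the free phenol closes ring C on one iminium carbon with loss of dimethylamine, hydrolysis of the other releases the aldehyde, and benzyl ethers are inert to POCl3/DMF.

Step 3
Reactants: 4 5,7-bis(benzyloxy)-4-oxo-4H-chromene-3-carbaldehyde; 5 (methoxymethyl)triphenylphosphonium chloride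
Product: 7 5,7-bis(benzyloxy)-3-(2-methoxyvinyl)-4H-chromen-4-one (E/Z mixture), via methoxymethylene ylide 6 (not isolated)
Conditions: 5 (1.3 equiv), NaN(SiMe3)2 (1.2 equiv), THF, 0 °C; then 4, −78 → 0 °C
Reagents that add atoms: none
Why: Wittig olefination, a reaction known for 3-formylchromones; the formyl carbon outcompetes C2 for the ylide at low temperature, the salt is kept in slight excess over the base so that no free amide remains, and both olefin isomers serve equally well.

Step 4
Reactants: 7 5,7-bis(benzyloxy)-3-(2-methoxyvinyl)-4H-chromen-4-one; 8 trimethyl orthoformate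
Product: 10 2-[5,7-bis(benzyloxy)-4-oxo-4H-chromen-3-yl]malonaldehyde, via tetramethyl bis-acetal 9 (not isolated)
Conditions: 8 (3 equiv), BF3·OEt2 (cat.), CH2Cl2, −30 → 0 °C; then 2 M HCl, THF, rt
Reagents that add atoms: water O
Why: Lewis-acid-catalysed addition of an orthoformate to an enol ether (Müller-Cunradi-Pieroh type) places the new C1 unit on the carbon bound to C3, because only that regiochemistry passes through an oxygen-stabilised cation; the bis-acetal is then unmasked with aqueous acid, which the pyrone tolerates, rather than with the hydroxide that aminoacrolein routes need and that would open ring C.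

Step 5
Reactants: 10 2-[5,7-bis(benzyloxy)-4-oxo-4H-chromen-3-yl]malonaldehyde
Product: 11 (E)-2-[5,7-bis(benzyloxy)-4-oxo-4H-chromen-3-yl]-3-(trimethylsilyloxy)acrolein
Conditions: Me3SiCl, Et3N, CH2Cl2, 0 °C → rt; filtered under argon, used crude
Reagents that add atoms: chlorotrimethylsilane C[Si](C)(C)Cl
Why: O-silylation of a 1,3-dicarbonyl enol with Me3SiCl/Et3N is the standard entry to 3-silyloxy-2-enals; it also removes the acidic enol proton, and the moisture-sensitive product is taken on without chromatography.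

Step 6
Reactants: 12 benzyloxyacetyl chloride; 13 Meldrum's acid (2,2-dimethyl-1,3-dioxane-4,6-dione); 14 benzyl alcohol
Product: 16 benzyl 4-(benzyloxy)-3-oxobutanoate, via acyl Meldrum's acid 15 (not isolated)
Conditions: pyridine, CH2Cl2, 0 °C → rt; then 14, toluene, reflux
Reagents that add atoms: none
Why: Meldrum's acid synthesis of β-keto esters (C-acylation, then thermal alcoholysis with loss of acetone and CO2); the benzyl ester is chosen so that the carboxyl group can later be freed by hydrogenolysis and never by hydroxide.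

Step 7
Reactants: 16 benzyl 4-(benzyloxy)-3-oxobutanoate
Product: 17 benzyl (Z)-4-(benzyloxy)-3-(trimethylsilyloxy)but-2-enoate
Conditions: Me3SiCl, Et3N, toluene, rt
Reagents that add atoms: chlorotrimethylsilane C[Si](C)(C)Cl
Why: Soft enolisation and O-silylation of a β-keto ester, the first half of the standard two-stage preparation of 1,3-bis(silyloxy)dienes.

Step 8
Reactants: 17 benzyl (Z)-4-(benzyloxy)-3-(trimethylsilyloxy)but-2-enoate
Product: 19 (1Z,3Z)-1,4-bis(benzyloxy)-1,3-bis(trimethylsilyloxy)buta-1,3-diene, via lithium dienolate 18 (not isolated)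
Conditions: LiN(iPr)2 (LDA), THF, −78 °C; then Me3SiCl, −78 °C → rt; used crude
Reagents that add atoms: chlorotrimethylsilane C[Si](C)(C)Cl
Why: Kinetic γ-deprotonation of the silyl enol ether gives the extended ester enolate, which Me3SiCl traps on oxygen; 4-alkoxy members of this diene class are prepared in the same way.

Step 9
Reactants: 11 (E)-2-[5,7-bis(benzyloxy)-4-oxo-4H-chromen-3-yl]-3-(trimethylsilyloxy)acrolein; 19 (1Z,3Z)-1,4-bis(benzyloxy)-1,3-bis(trimethylsilyloxy)buta-1,3-diene
Product: 21 benzyl 3-(benzyloxy)-5-[5,7-bis(benzyloxy)-4-oxo-4H-chromen-3-yl]-2-hydroxybenzoate, via chlorotitanium chelate 20 (not isolated)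
Conditions: TiCl4 (1.1 equiv) on 11, CH2Cl2, −78 °C; then 19 (1.5 equiv), −78 → 10 °C; then 1 M HCl
Reagents that add atoms: none
Why: TiCl4 should displace the silyl group from the enol oxygen of 11 and give chelate 20, whose two CH termini are equivalent and strongly activated; the terminal, benzyloxy-bearing carbon of 19, the most nucleophilic site of the diene, adds to one of them in a vinylogous Mukaiyama aldol step and forms C2'-C3'. The carbon lying between the ester carbon and the former ketone carbon then attacks the second terminus, forms C5'-C6' and closes ring B in a 6-(enolendo)-exo-trig aldol closure, after which loss of both former aldehyde oxygens (as water and silanol) aromatises the ring. The closest known reaction type is the Lewis-acid-mediated formal [3+3] cyclocondensation of 1,3-bis(silyloxy)-1,3-dienes, 4-alkoxy dienes included, with 2-aryl-3-silyloxy-2-enals and -enones, which gives 5-aryl salicylates. No stereocentre is created. Regiochemistry needs no control, because the three-carbon partner is its own mirror image about the carbon that becomes C1'; the diene hands over its C3 oxygen as the free O4' hydroxyl, its ether oxygen as benzyl-capped O3' and its carboxyl carbon as the C5' substituent. The selectivity that is needed is attack at the enal and not at C2 of the pyrone; it rests on the covalent anchoring of the single equivalent of titanium on the malonaldehyde unit, on the O5 and O7 donors that damp the pyrone as an acceptor, and on the low temperature.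

Step 10
Reactants: 21 benzyl 3-(benzyloxy)-5-[5,7-bis(benzyloxy)-4-oxo-4H-chromen-3-yl]-2-hydroxybenzoate
Product: 22 benzyl 3-(benzyloxy)-5-[5,7-bis(benzyloxy)-4-oxo-4H-chromen-3-yl]-2-methoxybenzoate
Conditions: MeI, K2CO3, DMF, rt → 40 °C
Reagents that add atoms: iodomethane CI
Why: Williamson methylation of the only free hydroxyl (O4'); K2CO3 in dry DMF overcomes the salicylate hydrogen bond without harming the isoflavone or the benzyl ester.

Step 11
Reactants: 22 benzyl 3-(benzyloxy)-5-[5,7-bis(benzyloxy)-4-oxo-4H-chromen-3-yl]-2-methoxybenzoate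
Product: 23 5-(5,7-dihydroxy-4-oxo-4H-chromen-3-yl)-3-hydroxy-2-methoxybenzoic acid
Conditions: H2 (1 atm), 10% Pd/C, THF-MeOH, rt, stopped at full debenzylation
Reagents that add atoms: none
Why: Catalytic hydrogenolysis cleaves the three aryl benzyl ethers and the benzyl ester much faster than it saturates C2=C3 of an isoflavone, and it is placed here because no diene, aldehyde or sulfur is yet in the molecule.

Step 12
Reactants: 23 5-(5,7-dihydroxy-4-oxo-4H-chromen-3-yl)-3-hydroxy-2-methoxybenzoic acid
Product: 25 3-(tert-butyldimethylsilyloxy)-5-[7-(tert-butyldimethylsilyloxy)-5-hydroxy-4-oxo-4H-chromen-3-yl]-2-methoxybenzoic acid, via silyl ester 24 (not isolated)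
Conditions: TBSCl (4 equiv), imidazole, DMF, rt; then AcOH-THF-H2O, rt
Reagents that add atoms: tert-butyldimethylsilyl chloride CC(C)(C)[Si](C)(C)Cl
Why: Imidazole-promoted silylation covers O7, O3' and the acid, the 5-OH should stay free because its hydrogen bond to C4=O makes it the poorest nucleophile, and mild aqueous acid then hydrolyses only the silyl ester since aryl silyl ethers tolerate acid.

Step 13
Reactants: 25 3-(tert-butyldimethylsilyloxy)-5-[7-(tert-butyldimethylsilyloxy)-5-hydroxy-4-oxo-4H-chromen-3-yl]-2-methoxybenzoic acid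
Product: 26 S-ethyl 3-(tert-butyldimethylsilyloxy)-5-[7-(tert-butyldimethylsilyloxy)-5-hydroxy-4-oxo-4H-chromen-3-yl]-2-methoxybenzenecarbothioate
Conditions: EtSH, EDC·HCl, DMAP (cat.), CH2Cl2, 0 °C → rt
Reagents that add atoms: ethanethiol CCS
Why: Carbodiimide/DMAP (Steglich-type) thioesterification; the thiol is far more nucleophilic than the chelated 5-OH, and the near-neutral medium spares the aryl silyl ethers.

Step 14
Reactants: 26 S-ethyl 3-(tert-butyldimethylsilyloxy)-5-[7-(tert-butyldimethylsilyloxy)-5-hydroxy-4-oxo-4H-chromen-3-yl]-2-methoxybenzenecarbothioate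
Product: 27 3-(tert-butyldimethylsilyloxy)-5-[7-(tert-butyldimethylsilyloxy)-5-hydroxy-4-oxo-4H-chromen-3-yl]-2-methoxybenzaldehyde
Conditions: Et3SiH, 10% Pd/C, acetone, rt
Reagents that add atoms: none
Why: Fukuyama reduction: zerovalent palladium inserts into the C-S bond and the silane delivers hydride, so the reaction stops at the aldehyde and, unlike aluminium or boron hydrides, leaves C4=O and C2=C3 of the pyrone untouched.

Step 15
Reactants: 28 methallyl chloride (3-chloro-2-methylprop-1-ene); 29 triethyl phosphite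
Product: 30 diethyl (2-methylallyl)phosphonate
Conditions: NaI (cat.), neat, 130 °C
Reagents that add atoms: none
Why: Michaelis-Arbuzov reaction of a primary allylic chloride, accelerated by catalytic iodide and driven by loss of the volatile alkyl chloride.

Step 16
Reactants: 27 3-(tert-butyldimethylsilyloxy)-5-[7-(tert-butyldimethylsilyloxy)-5-hydroxy-4-oxo-4H-chromen-3-yl]-2-methoxybenzaldehyde; 30 diethyl (2-methylallyl)phosphonate
Product: 32 7-(tert-butyldimethylsilyloxy)-3-{3-(tert-butyldimethylsilyloxy)-4-methoxy-5-[(1E)-3-methylbuta-1,3-dien-1-yl]phenyl}-5-hydroxy-4H-chromen-4-one, via lithiated phosphonate 31 (not isolated)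
Conditions: 30 (2.3 equiv), n-BuLi (2.2 equiv), THF, −78 °C; then 27, DMPU, −78 °C → rt
Reagents that add atoms: none
Why: Horner-Wadsworth-Emmons olefination with an allylic phosphonate: the first equivalent of anion only deprotonates the 5-OH (the phenoxide further damps the pyrone), the second adds through its α-carbon to the aldehyde, and elimination from the equilibrated adduct should give the E olefin, as is usual for aryl aldehydes.

Step 17
Reactants: 32 7-(tert-butyldimethylsilyloxy)-3-{3-(tert-butyldimethylsilyloxy)-4-methoxy-5-[(1E)-3-methylbuta-1,3-dien-1-yl]phenyl}-5-hydroxy-4H-chromen-4-one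
Product: 33 5,7-dihydroxy-3-{3-hydroxy-4-methoxy-5-[(1E)-3-methylbuta-1,3-dien-1-yl]phenyl}-4H-chromen-4-one (target)
Conditions: Bu4NF, AcOH, THF, 0 °C
Reagents that add atoms: none
Why: Fluoride-induced cleavage of aryl silyl ethers; acetic acid buffers the phenoxides, so neither the pyrone nor the diene sees strong base or acid and the E geometry is kept.

**Compound list**
1 | 2,4,6-trihydroxyacetophenone | CC(=O)c1c(O)cc(O)cc1O | starting material
2 | benzyl bromide | BrCc1ccccc1 | starting material
3 | 1-[2,4-bis(benzyloxy)-6-hydroxyphenyl]ethan-1-one | CC(=O)c1c(O)cc(OCc2ccccc2)cc1OCc1ccccc1 | intermediate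
4 | 5,7-bis(benzyloxy)-4-oxo-4H-chromene-3-carbaldehyde | O=Cc1coc2cc(OCc3ccccc3)cc(OCc3ccccc3)c2c1=O | intermediate
5 | (methoxymethyl)triphenylphosphonium chloride | COC[P+](c1ccccc1)(c1ccccc1)c1ccccc1.[Cl-] | starting material
6 | (methoxymethylidene)triphenylphosphorane | COC=P(c1ccccc1)(c1ccccc1)c1ccccc1 | intermediate (not isolated)
7 | 5,7-bis(benzyloxy)-3-(2-methoxyvinyl)-4H-chromen-4-one (E/Z mixture, E isomer drawn) | CO/C=C/c1coc2cc(OCc3ccccc3)cc(OCc3ccccc3)c2c1=O | intermediate
8 | trimethyl orthoformate | COC(OC)OC | starting material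
9 | 5,7-bis(benzyloxy)-3-(1,1,3,3-tetramethoxypropan-2-yl)-4H-chromen-4-one | COC(OC)C(C(OC)OC)c1coc2cc(OCc3ccccc3)cc(OCc3ccccc3)c2c1=O | intermediate (not isolated)
10 | 2-[5,7-bis(benzyloxy)-4-oxo-4H-chromen-3-yl]malonaldehyde (dialdehyde tautomer drawn, enol expected) | O=CC(C=O)c1coc2cc(OCc3ccccc3)cc(OCc3ccccc3)c2c1=O | intermediate
11 | (E)-2-[5,7-bis(benzyloxy)-4-oxo-4H-chromen-3-yl]-3-(trimethylsilyloxy)acrolein | O=C/C(=C/O[Si](C)(C)C)c1coc2cc(OCc3ccccc3)cc(OCc3ccccc3)c2c1=O | intermediate
12 | benzyloxyacetyl chloride | O=C(Cl)COCc1ccccc1 | starting material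
13 | Meldrum's acid | CC1(C)OC(=O)CC(=O)O1 | starting material
14 | benzyl alcohol | OCc1ccccc1 | starting material
15 | 5-[2-(benzyloxy)-1-hydroxyethylidene]-2,2-dimethyl-1,3-dioxane-4,6-dione | CC1(C)OC(=O)C(=C(O)COCc2ccccc2)C(=O)O1 | intermediate (not isolated)
16 | benzyl 4-(benzyloxy)-3-oxobutanoate | O=C(CC(=O)COCc1ccccc1)OCc1ccccc1 | intermediate
17 | benzyl (Z)-4-(benzyloxy)-3-(trimethylsilyloxy)but-2-enoate | O=C(OCc1ccccc1)/C=C(\O[Si](C)(C)C)COCc1ccccc1 | intermediate
18 | lithium (1E,3Z)-1,4-bis(benzyloxy)-3-(trimethylsilyloxy)buta-1,3-dien-1-olate | c1ccccc1CO/C([O-])=C/C(O[Si](C)(C)C)=C/OCc1ccccc1.[Li+] | intermediate (not isolated)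
19 | (1Z,3Z)-1,4-bis(benzyloxy)-1,3-bis(trimethylsilyloxy)buta-1,3-diene | c1ccccc1CO/C(O[Si](C)(C)C)=C/C(O[Si](C)(C)C)=C/OCc1ccccc1 | intermediate
20 | trichloro{(Z)-2-[5,7-bis(benzyloxy)-4-oxo-4H-chromen-3-yl]-3-oxoprop-1-en-1-olato}titanium | O=C/C(=C\O[Ti](Cl)(Cl)Cl)c1coc2cc(OCc3ccccc3)cc(OCc3ccccc3)c2c1=O | intermediate (not isolated)
21 | benzyl 3-(benzyloxy)-5-[5,7-bis(benzyloxy)-4-oxo-4H-chromen-3-yl]-2-hydroxybenzoate | O=C(OCc1ccccc1)c1cc(-c2coc3cc(OCc4ccccc4)cc(OCc4ccccc4)c3c2=O)cc(OCc2ccccc2)c1O | intermediate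
22 | benzyl 3-(benzyloxy)-5-[5,7-bis(benzyloxy)-4-oxo-4H-chromen-3-yl]-2-methoxybenzoate | COc1c(OCc2ccccc2)cc(-c2coc3cc(OCc4ccccc4)cc(OCc4ccccc4)c3c2=O)cc1C(=O)OCc1ccccc1 | intermediate
23 | 5-(5,7-dihydroxy-4-oxo-4H-chromen-3-yl)-3-hydroxy-2-methoxybenzoic acid | COc1c(O)cc(-c2coc3cc(O)cc(O)c3c2=O)cc1C(=O)O | intermediate
24 | tert-butyldimethylsilyl 3-(tert-butyldimethylsilyloxy)-5-[7-(tert-butyldimethylsilyloxy)-5-hydroxy-4-oxo-4H-chromen-3-yl]-2-methoxybenzoate | COc1c(O[Si](C)(C)C(C)(C)C)cc(-c2coc3cc(O[Si](C)(C)C(C)(C)C)cc(O)c3c2=O)cc1C(=O)O[Si](C)(C)C(C)(C)C | intermediate (not isolated)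
25 | 3-(tert-butyldimethylsilyloxy)-5-[7-(tert-butyldimethylsilyloxy)-5-hydroxy-4-oxo-4H-chromen-3-yl]-2-methoxybenzoic acid | COc1c(O[Si](C)(C)C(C)(C)C)cc(-c2coc3cc(O[Si](C)(C)C(C)(C)C)cc(O)c3c2=O)cc1C(=O)O | intermediate
26 | S-ethyl 3-(tert-butyldimethylsilyloxy)-5-[7-(tert-butyldimethylsilyloxy)-5-hydroxy-4-oxo-4H-chromen-3-yl]-2-methoxybenzenecarbothioate | CCSC(=O)c1cc(-c2coc3cc(O[Si](C)(C)C(C)(C)C)cc(O)c3c2=O)cc(O[Si](C)(C)C(C)(C)C)c1OC | intermediate
27 | 3-(tert-butyldimethylsilyloxy)-5-[7-(tert-butyldimethylsilyloxy)-5-hydroxy-4-oxo-4H-chromen-3-yl]-2-methoxybenzaldehyde | COc1c(O[Si](C)(C)C(C)(C)C)cc(-c2coc3cc(O[Si](C)(C)C(C)(C)C)cc(O)c3c2=O)cc1C=O | intermediate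
28 | methallyl chloride | C=C(C)CCl | starting material
29 | triethyl phosphite | CCOP(OCC)OCC | starting material
30 | diethyl (2-methylallyl)phosphonate | C=C(C)CP(=O)(OCC)OCC | intermediate
31 | lithiated diethyl (2-methylallyl)phosphonate | [Li+].C=C(C)[CH-]P(=O)(OCC)OCC | intermediate (not isolated)
32 | 7-(tert-butyldimethylsilyloxy)-3-{3-(tert-butyldimethylsilyloxy)-4-methoxy-5-[(1E)-3-methylbuta-1,3-dien-1-yl]phenyl}-5-hydroxy-4H-chromen-4-one | C=C(C)/C=C/c1cc(-c2coc3cc(O[Si](C)(C)C(C)(C)C)cc(O)c3c2=O)cc(O[Si](C)(C)C(C)(C)C)c1OC | intermediate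
33 | 5,7-dihydroxy-3-{3-hydroxy-4-methoxy-5-[(1E)-3-methylbuta-1,3-dien-1-yl]phenyl}-4H-chromen-4-one | C=C(C)/C=C/c1cc(-c2coc3cc(O)cc(O)c3c2=O)cc(O)c1OC | target

**Count**
Total steps: 17. Longest linear sequence: 13 (steps 1-5, 9-14, 16, 17).

**Steps most likely to fail**

Step 9.
- What may go wrong: the pyrone carbonyl, helped by O5, may capture the titanium. That would invite conjugate attack of the diene at C2 with opening of ring C, and chelation-assisted loss of the benzyl groups at O5 or O3' on warming.
- Fallback idea: ring B is still built from the same diene, but the chromone is kept out of the Lewis acid step and C3-C1' is made by cross-coupling. The fallback sets out from 19 and 3 and comes back at 21.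
- Ring B partner: diene 19 is condensed with 1,1,3,3-tetramethoxypropane under catalytic Me3SiOTf to benzyl 3-(benzyloxy)-2-hydroxybenzoate F1. NBS in MeCN brominates para to the phenol and meta to the ester to give benzyl 3-(benzyloxy)-5-bromo-2-hydroxybenzoate F2. Miyaura borylation (B2pin2, PdCl2(dppf), KOAc, dioxane) gives benzyl 3-(benzyloxy)-2-hydroxy-5-(4,4,5,5-tetramethyl-1,3,2-dioxaborolan-2-yl)benzoate F3.
- Chromone partner: in parallel 3 is heated with DMF dimethyl acetal to (E)-1-[2,4-bis(benzyloxy)-6-hydroxyphenyl]-3-(dimethylamino)prop-2-en-1-one F4. Iodine in MeOH closes it to 5,7-bis(benzyloxy)-3-iodo-4H-chromen-4-one F5.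
- Junction: Suzuki-Miyaura coupling of F3 and F5 (Pd(PPh3)4, Na2CO3, DME-H2O) gives 21.

Step 4.
- What may go wrong: the pyrone carbonyl may hold back the boron catalyst. During hydrolysis or storage the enol oxygen of the malonaldehyde may add to C2 of the protonated pyrone and open ring C, or a formyl group may be lost.
- Fallback: the free malonaldehyde and its silylation are bypassed. The fallback sets out from 9, now isolated after a buffered quench, and comes back at 21. Catalytic TsOH in wet acetone hydrolyses one acetal and eliminates methanol, stopping at (E)-2-[5,7-bis(benzyloxy)-4-oxo-4H-chromen-3-yl]-3-methoxyacrolein F6, which has no acidic or nucleophilic OH. F6 then serves as the 1,3-dielectrophile toward 19 under TiCl4, in the manner of 3-alkoxy-2-enones. Both orientations give 21, because the unit is symmetric about the future C1'.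

Step 16.
- What may go wrong: the allyl phosphonate anion may react through its γ-carbon or add to C2 of the pyrone, the adduct may collapse slowly, and E selectivity may erode.
- Fallback: carbanions are avoided and the diene is built in two bonds. The fallback sets out from 27 and comes back at 32. Takai olefination (CrCl2, CHI3, THF, 0 °C) turns 27 into 7-(tert-butyldimethylsilyloxy)-3-{3-(tert-butyldimethylsilyloxy)-5-[(E)-2-iodovinyl]-4-methoxyphenyl}-5-hydroxy-4H-chromen-4-one F7. Stereoretentive Suzuki-Miyaura coupling with isopropenylboronic acid pinacol ester (PdCl2(dppf), K3PO4, THF-H2O, rt) gives 32.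

**Further compounds**
F1 | step 9 | benzyl 3-(benzyloxy)-2-hydroxybenzoate | O=C(OCc1ccccc1)c1cccc(OCc2ccccc2)c1O
F2 | step 9 | benzyl 3-(benzyloxy)-5-bromo-2-hydroxybenzoate | O=C(OCc1ccccc1)c1cc(Br)cc(OCc2ccccc2)c1O
F3 | step 9 | benzyl 3-(benzyloxy)-2-hydroxy-5-(4,4,5,5-tetramethyl-1,3,2-dioxaborolan-2-yl)benzoate | O=C(OCc1ccccc1)c1cc(B2OC(C)(C)C(C)(C)O2)cc(OCc2ccccc2)c1O
F4 | step 9 | (E)-1-[2,4-bis(benzyloxy)-6-hydroxyphenyl]-3-(dimethylamino)prop-2-en-1-one | CN(C)/C=C/C(=O)c1c(O)cc(OCc2ccccc2)cc1OCc1ccccc1
F5 | step 9 | 5,7-bis(benzyloxy)-3-iodo-4H-chromen-4-one | O=c1c(I)coc2cc(OCc3ccccc3)cc(OCc3ccccc3)c12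
F6 | step 4 | (E)-2-[5,7-bis(benzyloxy)-4-oxo-4H-chromen-3-yl]-3-methoxyacrolein | O=C/C(=C/OC)c1coc2cc(OCc3ccccc3)cc(OCc3ccccc3)c2c1=O
F7 | step 16 | 7-(tert-butyldimethylsilyloxy)-3-{3-(tert-butyldimethylsilyloxy)-5-[(E)-2-iodovinyl]-4-methoxyphenyl}-5-hydroxy-4H-chromen-4-one | COc1c(O[Si](C)(C)C(C)(C)C)cc(-c2coc3cc(O[Si](C)(C)C(C)(C)C)cc(O)c3c2=O)cc1/C=C/I
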